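**Plan** (numbering used throughout: ring C1 bears the side chain, C2 and C3 the angelates, C4 the methyl, C4/C5 the epoxide, C6 is CH2; side chain C7 (=CH2), C8 (OAc), C9–C11 prenyl)
1. Cuts, in retrosynthetic order: both angelate C–O bonds; the oxirane (back to C4=C5 next to a cis C2,C3-diol); C10=C11 (metathesis) and C8–C9 (allylation of a C8 aldehyde); the C7 methylene; then ring bonds C2–C3 and C4–C5 together.
2. Enabling feature: O–C2 and the chain C1–C7–C8(–O) can be tied into a 2-methoxy-2,3-dihydrofuran (temporary acetal ring, C8 as masked aldehyde). Its enol ether C2=C1 plus a vinyl group (C6=C5) is a 1-alkoxy-2-alkyldiene, and C3(O)–C4(CH3) is the retron of (E)-1-nitropropene (nitro = activating group and latent C3 oxygen).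
3. Forward: dihydrofuran diene, then the [4+2] closes the carbocycle onto it; hydrogenation, Nef, dehydrogenation and 1,2-reduction give the bicyclic cis-allylic alcohol.
4. The furanoid ring is then opened to the lactol, C7 is methylenated, C8 allylated and acetylated, the prenyl end made by metathesis; the oxirane closes last but one, the angelates last.
5. Stereochemistry: C1/C2 cis from hydrogenation to the cis-fused bicycle; C3 from convex-face hydride delivery; C4/C5 from hydroxyl-directed epoxidation; C8 (S) and the absolute configuration from B-allyldiisopinocampheylborane on the racemic lactol, with separation of the two diastereomers.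

Key step: step 4

Remark: the target is read as the all-cis ring isomer (side chain, both acyloxy groups and the epoxide oxygen on one face, C4-methyl on the other) with 8S; compounds 5–16 are racemic, and 7–16 are drawn as the enantiomer that leads on to the target.

**Step 1**
Reactants: 1 1-nitropropan-2-ol
Product: 3 (E)-1-nitroprop-1-ene, via 1-nitropropan-2-yl methanesulfonate 2 (not isolated)
Conditions: MsCl, Et3N (2.2 equiv), CH2Cl2, −10 → 0 °C; distil
Reagents that add atoms: none
Why: Mesylation of the β-nitro alcohol and E1cB elimination (nitroaldol dehydration) should give the conjugated nitroalkene as the stable E isomer.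

**Step 2**
Reactants: 4 2,5-dimethoxytetrahydrofuran-3-carbaldehyde
Product: 5 rac-2-methoxy-2,3-dihydrofuran-4-carbaldehyde
Conditions: DBU (0.2 equiv), CH2Cl2, rt
Reagents that add atoms: none
Why: Base-catalysed E1cB β-elimination of methanol from the β-alkoxy aldehyde should give the push–pull enal, which should not lose the second methanol in the absence of acid.

**Step 3**
Reactants: 5 rac-2-methoxy-2,3-dihydrofuran-4-carbaldehyde
Product: 6 rac-4-ethenyl-2-methoxy-2,3-dihydrofuran
Conditions: Ph3PCH3Br, KOt-Bu, THF, 0 °C → rt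
Reagents that add atoms: methyltriphenylphosphonium bromide, C[P+](c1ccccc1)(c1ccccc1)c1ccccc1.[Br-]
Why: Wittig methylenation with the non-stabilised ylide installs the vinyl group and completes the 1-alkoxy-2-alkylbuta-1,3-diene, the acetal being stable to base.

**Step 4**
Reactants: 6 rac-4-ethenyl-2-methoxy-2,3-dihydrofuran; 3 (E)-1-nitroprop-1-ene
Product: 7 rac-2-methoxy-6-methyl-7-nitro-2,3,5,6,7,7a-hexahydro-1-benzofuran
Conditions: toluene, BHT (cat.), 50 °C, sealed tube
Reagents that add atoms: none
Why: Thermal normal-demand Diels–Alder reaction, a concerted but asynchronous suprafacial [4π+2π] cycloaddition between the 1-alkoxy-2-alkyldiene of 6 (O–C2=C1–C6=C5) and the nitroalkene, whose closest known type is the cycloaddition of 1-alkoxy- and 1-silyloxybuta-1,3-dienes with nitroalkenes. The cyclohexene ring is closed in this six-membered pericyclic mode, C2–C3 and C4–C5 being formed together on the pre-existing dihydrofuran. Regioselectivity is the selectivity that matters: the ring oxygen puts the largest HOMO coefficient on the terminal CH2 (C5), which pairs with the nitroalkene β-carbon (C4), so the nitro-bearing carbon (C3) bonds to the oxygen-bearing C2. The new stereocentre C2 (C-7a) is set relative to the acetal carbon by approach of the dienophile anti to the methoxy group; the centres at C3 and C4 follow from endo nitro and the E alkene but are erased in steps 6 and 7, so endo/exo and facial mixtures converge. Chemoselectivity for the carbodiene [4+2] over hetero-cycloaddition of the nitroalkene onto the enol ether should be secured by the freely s-cis diene and the absence of a Lewis acid.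

**Step 5**
Reactants: 7 rac-2-methoxy-6-methyl-7-nitro-2,3,5,6,7,7a-hexahydro-1-benzofuran
Product: 8 rac-cis-fused 2-methoxy-6-methyl-7-nitro-octahydro-1-benzofuran
Conditions: H2 (1 atm), 5% Pd/C, EtOAc, rt
Reagents that add atoms: none
Why: Heterogeneous hydrogenation of the ring-fusion alkene from the convex face (syn to H-7a) should give the cis-fused bicycle, i.e. C1–C7 cis to C2–O, while the secondary aliphatic nitro group is expected to survive these mild conditions.

**Step 6**
Reactants: 8 rac-cis-fused 2-methoxy-6-methyl-7-nitro-octahydro-1-benzofuran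
Product: 10 rac-cis-fused 2-methoxy-6-methyl-hexahydro-1-benzofuran-7(2H)-one, via sodium nitronate 9 (not isolated)
Conditions: NaOMe, MeOH, 0 °C; then O3, CH2Cl2/MeOH, −78 °C; N2 purge
Reagents that add atoms: ozone, [O-][O+]=O
Why: Oxidative Nef reaction (ozonolysis of the nitronate C=N bond) unmasks the C3 carbonyl; no alkene is left to compete and the C3/C4 stereocentres of the cycloaddition lose their significance.

**Step 7**
Reactants: 10 rac-cis-fused 2-methoxy-6-methyl-hexahydro-1-benzofuran-7(2H)-one
Product: 13 rac-cis-fused 2-methoxy-6-methyl-3,3a,4,7a-tetrahydro-1-benzofuran-7(2H)-one, via lithium enolate 11 (not isolated), via α-sulfilimino ketone 12 (not isolated)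
Conditions: LiN(SiMe3)2, THF, −78 °C; then N-tert-butylbenzenesulfinimidoyl chloride, −78 °C
Reagents that add atoms: none
Why: Mukaiyama dehydrogenation: the kinetic enolate should form on the methyl-bearing side, away from the α-alkoxy ring-fusion methine, and S-transfer followed by syn-elimination of the sulfenamide gives the C4=C5 enone.

**Step 8**
Reactants: 13 rac-cis-fused 2-methoxy-6-methyl-3,3a,4,7a-tetrahydro-1-benzofuran-7(2H)-one
Product: 14 rac-2-methoxy-6-methyl-2,3,3a,4,7,7a-hexahydro-1-benzofuran-7-ol (7-OH cis to O-1)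
Conditions: NaBH4, CeCl3·7H2O, MeOH, −78 → −20 °C
Reagents that add atoms: none
Why: Luche 1,2-reduction; hydride should attack the convex face of the cis-fused bicycle, anti to the adjacent C–O bond, placing the C3 hydroxyl cis to the C2 oxygen.

**Step 9**
Reactants: 14 rac-2-methoxy-6-methyl-2,3,3a,4,7,7a-hexahydro-1-benzofuran-7-ol
Product: 15 rac-6-methyl-2,3,3a,4,7,7a-hexahydro-1-benzofuran-2,7-diol
Conditions: AcOH/H2O/THF (3:1:1), rt
Reagents that add atoms: water, O
Why: Mild acid hydrolysis of the mixed methyl acetal gives the lactol (masked γ-hydroxy aldehyde at C8), which the allylic alcohol and trisubstituted alkene should tolerate.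

**Step 10**
Reactants: 15 rac-6-methyl-2,3,3a,4,7,7a-hexahydro-1-benzofuran-2,7-diol
Product: 16 rac-6-methyl-3-methylidene-2,3,3a,4,7,7a-hexahydro-1-benzofuran-2,7-diol
Conditions: aq. CH2O (37%), pyrrolidine (0.1 equiv), EtCO2H (0.1 equiv), i-PrOH, 45 °C
Reagents that add atoms: formaldehyde, C=O
Why: Amine/acid-catalysed Mannich condensation–elimination (α-methylenation of aldehydes) on the open hydroxy-aldehyde tautomer installs C7=CH2, and re-closure to the lactol protects the enal from double-bond migration.

**Step 11**
Reactants: 16 rac-6-methyl-3-methylidene-2,3,3a,4,7,7a-hexahydro-1-benzofuran-2,7-diol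
Product: 17 all-cis 6-[(3S)-3-hydroxyhexa-1,5-dien-2-yl]-3-methylcyclohex-3-ene-1,2-diol with the ring configuration of the target
Conditions: B-allyldiisopinocampheylborane from (+)-α-pinene (3 equiv), Et2O, −78 °C → rt; then NaBO3·4H2O, THF/H2O; chromatography
Reagents that add atoms: B-allyldiisopinocampheylborane, C=CCB([C@@H]1C[C@@H]2C[C@H]([C@H]1C)C2(C)C)[C@@H]1C[C@@H]2C[C@H]([C@H]1C)C2(C)C
Why: Reagent-controlled Brown allylboration through a chair six-membered transition state on the open enal tautomer should set C8 as S in both enantiomers of 16, so the racemate becomes two diastereomers; 17 is kept and its diastereomer with the ring centres inverted is removed by chromatography.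

**Step 12**
Reactants: 17 all-cis 6-[(3S)-3-hydroxyhexa-1,5-dien-2-yl]-3-methylcyclohex-3-ene-1,2-diol
Product: 20 (3S)-2-[all-cis-2,3-dihydroxy-4-methylcyclohex-4-en-1-yl]hexa-1,5-dien-3-yl acetate, via cyclic phenylboronate 18 (not isolated), via acetylated phenylboronate 19 (not isolated)
Conditions: PhB(OH)2, toluene, 4 Å MS, rt; then Ac2O, pyridine, DMAP (cat.), 0 °C; then pinacol, rt
Reagents that add atoms: acetic anhydride, CC(=O)OC(C)=O
Why: Transient protection of the cis-1,2-diol as its cyclic phenylboronate leaves only the C8 hydroxyl for acetylation, and transesterification with pinacol then frees the diol.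

**Step 13**
Reactants: 20 (3S)-2-[all-cis-2,3-dihydroxy-4-methylcyclohex-4-en-1-yl]hexa-1,5-dien-3-yl acetate
Product: 21 (3S)-2-[all-cis-2,3-dihydroxy-4-methylcyclohex-4-en-1-yl]-6-methylhepta-1,5-dien-3-yl acetate
Conditions: second-generation Grubbs catalyst (5 mol%), 2-methylbut-2-ene (excess), CH2Cl2, 40 °C
Reagents that add atoms: 2-methylbut-2-ene, CC=C(C)C
Why: Olefin cross-metathesis of the monosubstituted alkene with 2-methylbut-2-ene gives the prenyl terminus, the 1,1-disubstituted and ring trisubstituted alkenes being too hindered to react.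

**Step 14**
Reactants: 21 (3S)-2-[all-cis-2,3-dihydroxy-4-methylcyclohex-4-en-1-yl]-6-methylhepta-1,5-dien-3-yl acetate
Product: 22 (3S)-2-[all-cis-4,5-epoxy-2,3-dihydroxy-4-methylcyclohexyl]-6-methylhepta-1,5-dien-3-yl acetate
Conditions: VO(acac)2 (5 mol%), t-BuOOH (1.5 equiv), CH2Cl2, 0 °C
Reagents that add atoms: tert-butyl hydroperoxide, CC(C)(C)OO
Why: Hydroxyl-directed epoxidation delivers oxygen from the vanadium alkylperoxide bound to the allylic C3–OH to the syn face of C4=C5, setting both oxirane centres cis to the diol, while the side-chain alkenes, which lack an allylic hydroxyl, should react far more slowly.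

**Step 15**
Reactants: 22 (3S)-2-[all-cis-4,5-epoxy-2,3-dihydroxy-4-methylcyclohexyl]-6-methylhepta-1,5-dien-3-yl acetate
Product: 23 CNP0188566.2
Conditions: angelic acid, 2,4,6-trichlorobenzoyl chloride, Et3N, toluene, rt; then 22, 80 °C
Reagents that add atoms: angelic acid, C/C=C(/C)C(=O)O
Why: Yamaguchi-type esterification of both secondary hydroxyls through the mixed anhydride, run without DMAP so that the Z (angelate) geometry is not isomerised to tiglate.

**Compound list**
1 | 1-nitropropan-2-ol (racemic) | CC(O)C[N+](=O)[O-] | starting material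
2 | 1-nitropropan-2-yl methanesulfonate | CC(C[N+](=O)[O-])OS(C)(=O)=O | intermediate (not isolated)
3 | (E)-1-nitroprop-1-ene | C/C=C/[N+](=O)[O-] | intermediate
4 | 2,5-dimethoxytetrahydrofuran-3-carbaldehyde (commercial mixture of stereoisomers) | COC1CC(C=O)C(OC)O1 | starting material
5 | rac-2-methoxy-2,3-dihydrofuran-4-carbaldehyde | COC1CC(C=O)=CO1 | intermediate
6 | rac-4-ethenyl-2-methoxy-2,3-dihydrofuran | COC1CC(C=C)=CO1 | intermediate
7 | rac-2-methoxy-6-methyl-7-nitro-2,3,5,6,7,7a-hexahydro-1-benzofuran (NO2 cis to O-1 at C-7a, 6-CH3 trans to NO2; acetal carbon as formed, mainly OMe anti to C-7) | COC1O[C@H]2[C@@H]([N+](=O)[O-])[C@H](C)CC=C2C1 | intermediate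
8 | rac-cis-fused 2-methoxy-6-methyl-7-nitro-octahydro-1-benzofuran (H-3a cis to H-7a) | COC1O[C@H]2[C@@H]([N+](=O)[O-])[C@H](C)CC[C@H]2C1 | intermediate
9 | sodium nitronate of 8 | COC1O[C@H]2C(=[N+]([O-])[O-])[C@H](C)CC[C@H]2C1.[Na+] | intermediate (not isolated)
10 | rac-cis-fused 2-methoxy-6-methyl-hexahydro-1-benzofuran-7(2H)-one (C-6 epimers) | COC1O[C@H]2C(=O)C(C)CC[C@H]2C1 | intermediate
11 | lithium enolate of 10 (C6=C7 enolate) | COC1O[C@H]2C([O-])=C(C)CC[C@H]2C1.[Li+] | intermediate (not isolated)
12 | 6-(N-tert-butyl-S-phenylsulfilimino) derivative of 10 | COC1O[C@H]2C(=O)C(C)(S(=NC(C)(C)C)c3ccccc3)CC[C@H]2C1 | intermediate (not isolated)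
13 | rac-cis-fused 2-methoxy-6-methyl-3,3a,4,7a-tetrahydro-1-benzofuran-7(2H)-one | COC1O[C@H]2C(=O)C(C)=CC[C@H]2C1 | intermediate
14 | rac-2-methoxy-6-methyl-2,3,3a,4,7,7a-hexahydro-1-benzofuran-7-ol (cis-fused, 7-OH cis to O-1) | COC1O[C@H]2[C@@H](O)C(C)=CC[C@H]2C1 | intermediate
15 | rac-6-methyl-2,3,3a,4,7,7a-hexahydro-1-benzofuran-2,7-diol (lactol, both anomers) | OC1O[C@H]2[C@@H](O)C(C)=CC[C@H]2C1 | intermediate
16 | rac-6-methyl-3-methylidene-2,3,3a,4,7,7a-hexahydro-1-benzofuran-2,7-diol | OC1O[C@H]2[C@@H](O)C(C)=CC[C@H]2C1=C | intermediate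
17 | all-cis 6-[(3S)-3-hydroxyhexa-1,5-dien-2-yl]-3-methylcyclohex-3-ene-1,2-diol, ring configuration of the target | C=C([C@H](CC=C)O)[C@@H]1CC=C(C)[C@H](O)[C@@H]1O | intermediate
18 | cyclic phenylboronate of the ring diol of 17 | C=C([C@H](CC=C)O)[C@@H]1CC=C(C)[C@@H]2OB(c3ccccc3)O[C@H]12 | intermediate (not isolated)
19 | side-chain acetate of 18 | C=C([C@H](CC=C)OC(C)=O)[C@@H]1CC=C(C)[C@@H]2OB(c3ccccc3)O[C@H]12 | intermediate (not isolated)
20 | (3S)-2-[all-cis-2,3-dihydroxy-4-methylcyclohex-4-en-1-yl]hexa-1,5-dien-3-yl acetate | C=C([C@H](CC=C)OC(C)=O)[C@@H]1CC=C(C)[C@H](O)[C@@H]1O | intermediate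
21 | (3S)-2-[all-cis-2,3-dihydroxy-4-methylcyclohex-4-en-1-yl]-6-methylhepta-1,5-dien-3-yl acetate | C=C([C@H](CC=C(C)C)OC(C)=O)[C@@H]1CC=C(C)[C@H](O)[C@@H]1O | intermediate
22 | (3S)-2-[all-cis-4,5-epoxy-2,3-dihydroxy-4-methylcyclohexyl]-6-methylhepta-1,5-dien-3-yl acetate (epoxide cis to both hydroxyls) | C=C([C@H](CC=C(C)C)OC(C)=O)[C@@H]1C[C@@H]2O[C@]2(C)[C@H](O)[C@@H]1O | intermediate
23 | CNP0188566.2: all-cis 1-[(3S)-3-acetoxy-6-methylhepta-1,5-dien-2-yl]-4,5-epoxy-4-methylcyclohexane-2,3-diyl bis[(Z)-2-methylbut-2-enoate] | C=C([C@H](CC=C(C)C)OC(C)=O)[C@@H]1C[C@@H]2O[C@]2(C)[C@H](OC(=O)/C(C)=C\C)[C@@H]1OC(=O)/C(C)=C\C | target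

**Totals**
Total step count: 15. Longest linear sequence: 14 steps (4 → 23, steps 2–15); step 1 makes the dienophile on a one-step side branch.

**Steps most likely to fail**

Step 6. The nitronate may expel the ring oxygen β to it (ring opening) or form incompletely at the hindered secondary carbon, so that the carbonyl is not unmasked cleanly. Fallback: set out from 8 and reduce the nitro group without a discrete nitronate, using SnCl2·2H2O, PhSH and Et3N in THF, to 2-methoxy-6-methyl-octahydro-1-benzofuran-7-one oxime F1. Cleave F1 reductively with aqueous TiCl3/NH4OAc (imine, then hydrolysis); this comes back to the route at 10.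

Step 11. Addition to the closed lactol may be slow, reagent control incomplete, or the two diastereomeric triols may co-elute, so that the two enantiomeric series are not separated. Fallback: resolve earlier. Set out from 14 and esterify with (S)-2-methoxy-2-phenylacetic acid (DCC, DMAP, CH2Cl2). Separate the two esters by chromatography or crystallisation, keeping the (S)-O-methylmandelate of the required enantiomer F2 and discarding the (S)-O-methylmandelate of the other enantiomer F3. Cleave F2 with K2CO3 in MeOH; this comes back to the route at 14 as a single enantiomer, after which steps 9–11 should give 17 without a separation.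

Step 15. The hindered cis-diol may acylate incompletely, the angeloyl groups may isomerise to tiglates, or the oxirane may open at 80 °C. Fallback: set out from 22 and acylate both hydroxyls at room temperature with 2-[bis(2,2,2-trifluoroethoxy)phosphoryl]propanoic acid (DCC, DMAP) to the bis(phosphonopropanoate) F4. Then build both Z-alkenes in place by Still–Gennari olefination with acetaldehyde (KN(SiMe3)2, 18-crown-6, THF, −78 °C); this comes back to the route at 23.

**Further compounds**
F1 | step 6 | 2-methoxy-6-methyl-octahydro-1-benzofuran-7-one oxime (cis-fused) | COC1O[C@H]2C(=NO)[C@H](C)CC[C@H]2C1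
F2 | step 11 | (S)-2-methoxy-2-phenylacetate of 14, required enantiomer | COC1O[C@H]2[C@@H](OC(=O)[C@@H](OC)c3ccccc3)C(C)=CC[C@H]2C1
F3 | step 11 | (S)-2-methoxy-2-phenylacetate of the enantiomer of 14 | COC1O[C@@H]2[C@H](OC(=O)[C@@H](OC)c3ccccc3)C(C)=CC[C@@H]2C1
F4 | step 15 | bis{2-[bis(2,2,2-trifluoroethoxy)phosphoryl]propanoate} of 22 | C=C([C@H](CC=C(C)C)OC(C)=O)[C@@H]1C[C@@H]2O[C@]2(C)[C@H](OC(=O)C(C)P(=O)(OCC(F)(F)F)OCC(F)(F)F)[C@@H]1OC(=O)C(C)P(=O)(OCC(F)(F)F)OCC(F)(F)F
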